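**Retrosynthetic overview**
1. Target 6 is a 2,2'-dihydroxy diaryl ether. Ring A (C1–C6) carries OH on C1, Br on C2 and C4, and the bridging O on C6; ring B (C1'–C6') carries the bridging O on C1', Br on C2', C4' and C5', and OH on C6'. The plan rests on each hydroxyl oxygen sitting ortho to the ether oxygen.
2. Both C–OH bonds (C1–O and C6'–O) are traced back to C–CHO: 6 ⇐ bis(formate) 5 ⇐ dialdehyde 4 by a double Baeyer–Villiger (Dakin-type) oxidation.
3. The ether bond C6–O is cut by SNAr: the phenoxide of tribromosalicylaldehyde 2 attacks fluoroaldehyde 3, whose fluoride is activated by the formyl group that later becomes the C1 hydroxyl.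
4. 2 ⇐ dibromination of 2-bromo-6-hydroxybenzaldehyde 1, which sets the 2',4',5'-tribromo pattern of ring B.
5. No ring is formed at any stage; both benzene rings are purchased and the sequence is linear, 1 → 2 → 4 → 5 → 6.

Key step: step 3

Remark on the chemistry: the target has no stereocentre and its diaryl ether axis should rotate freely, so it is achiral and the route needs no stereocontrol.

Step 1
Reactants: 1 2-bromo-6-hydroxybenzaldehyde
Product: 2 3,5,6-tribromo-2-hydroxybenzaldehyde
Conditions: Br2 (2.2 equiv), NaOAc, AcOH, rt → 50 °C
Reagents that add atoms: bromine, BrBr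
Why: Electrophilic aromatic bromination, in which the phenol oxygen (ortho/para), the formyl group (meta) and the C6 bromine (ortho/para) all direct to C3 and C5, the same two positions taken in the classical dibromination of salicylaldehyde, so two equivalents of bromine should stop at the tribromide.

Step 2
Reactants: 2 3,5,6-tribromo-2-hydroxybenzaldehyde; 3 2,4-dibromo-6-fluorobenzaldehyde
Product: 4 3,5,6-tribromo-2-(3,5-dibromo-2-formylphenoxy)benzaldehyde
Conditions: Cs2CO3, dry DMSO, 80 °C, N2
Reagents that add atoms: none
Why: Nucleophilic aromatic substitution by addition–elimination, in which the caesium phenoxide of 2 adds to the C–F carbon ortho to the formyl group of 3, the Meisenheimer adduct is stabilised by that formyl group, and fluoride should leave far faster than either bromide, so the C6–O ether bond forms with all five bromines kept.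

Step 3
Reactants: 4 3,5,6-tribromo-2-(3,5-dibromo-2-formylphenoxy)benzaldehyde
Product: 5 3,5,6-tribromo-2-[3,5-dibromo-2-(formyloxy)phenoxy]phenyl formate
Conditions: mCPBA (dried, excess), dry CH2Cl2, 0 °C → reflux
Reagents that add atoms: meta-chloroperoxybenzoic acid, O=C(OO)c1cccc(Cl)c1
Why: Double Baeyer–Villiger (Dakin-type) oxidation, in which the peracid adds to each formyl carbon to give a Criegee perhemiacetal and the aryl carbon (C1 of ring A, C6' of ring B) shifts from carbon to the proximal peroxide oxygen as 3-chlorobenzoate leaves, which makes the C1–O and C6'–O bonds as aryl formates. The closest known reaction type is the peracid oxidation of ortho-alkoxy- and ortho-aryloxybenzaldehydes to aryl formates. No ring is closed and no stereocentre is formed. The selectivity needed is aryl over hydride migration at two electron-poor aldehydes; the ether oxygen ortho to each migrating carbon should secure it, because its lone pair stabilises the positive charge that builds up on the migrating ring, and anhydrous peracid keeps the formates intact and closes the hydrate pathway to the carboxylic acids. The aryl bromides and the diaryl ether should be inert to the peracid, and an excess of oxidant with gentle heating answers the two doubly ortho-flanked carbonyl groups.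

Step 4
Reactants: 5 3,5,6-tribromo-2-[3,5-dibromo-2-(formyloxy)phenoxy]phenyl formate (crude from step 3)
Product: 6 3,5,6-tribromo-2-(3,5-dibromo-2-hydroxyphenoxy)phenol
Conditions: Et3N (cat.), MeOH–THF, rt
Reagents that add atoms: none
Why: Base-catalysed transesterification (methanolysis), since formates of acidic, electron-poor phenols are among the most labile esters and should pass both formyl groups to methanol at room temperature, while the weak amine base and short exposure give no occasion for aryl migration between the ortho oxygens.

**Compound list**
1 | 2-bromo-6-hydroxybenzaldehyde | O=Cc1c(O)cccc1Br | starting material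
2 | 3,5,6-tribromo-2-hydroxybenzaldehyde | O=Cc1c(O)c(Br)cc(Br)c1Br | intermediate
3 | 2,4-dibromo-6-fluorobenzaldehyde | O=Cc1c(F)cc(Br)cc1Br | starting material
4 | 3,5,6-tribromo-2-(3,5-dibromo-2-formylphenoxy)benzaldehyde | O=Cc1c(Br)cc(Br)cc1Oc1c(Br)cc(Br)c(Br)c1C=O | intermediate
5 | 3,5,6-tribromo-2-[3,5-dibromo-2-(formyloxy)phenoxy]phenyl formate | O=COc1c(Br)cc(Br)cc1Oc1c(Br)cc(Br)c(Br)c1OC=O | intermediate
6 | 3,5,6-tribromo-2-(3,5-dibromo-2-hydroxyphenoxy)phenol | Oc1c(Br)cc(Br)cc1Oc1c(Br)cc(Br)c(Br)c1O | target

Total step count: 4
Longest linear sequence: 4 steps (1 → 2 → 4 → 5 → 6)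

**Steps most likely to fail**

Step 3. Hydride rather than aryl migration may take place in one or both Criegee adducts, ending at carboxylic acids, and the peracid may add only slowly to the second, doubly ortho-flanked formyl group, so that the oxidation stalls half-way. The fallback sets out from 4 and comes back to the route at 6. Methylmagnesium bromide in THF at −78 °C should add to both formyl groups to give the diol 1-{2,4-dibromo-6-[3,4,6-tribromo-2-(1-hydroxyethyl)phenoxy]phenyl}ethanol F1 as a mixture of diastereomers. Dess–Martin periodinane should oxidise it to the diketone 1-[2-(2-acetyl-3,4,6-tribromophenoxy)-4,6-dibromophenyl]ethanone F2. Baeyer–Villiger oxidation with trifluoroperacetic acid (trifluoroacetic anhydride, urea–hydrogen peroxide, Na2HPO4, CH2Cl2) now has only methyl as the competing migrating group, so aryl migration should prevail and give the bis(acetate) 3,5,6-tribromo-2-[2-(acetyloxy)-3,5-dibromophenoxy]phenyl acetate F3. Methanolysis with K2CO3 in methanol followed by acidification should deliver 6.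

Step 2. The hindered, weakly basic phenoxide of 2 may attack too slowly, so that cleavage of the C–F bond of 3 by carbonate and adventitious water, or substitution of the bromide para to the formyl group, overtakes ether formation. The fallback sets out from 2 and comes back at 4. Ethylene glycol with catalytic TsOH in toluene under water removal should convert 2 into the acetal 3,4,6-tribromo-2-(1,3-dioxolan-2-yl)phenol F4, whose phenoxide is no longer conjugated to a carbonyl group and is therefore a better nucleophile. SNAr on 3 (Cs2CO3, DMSO) should give 2,4-dibromo-6-[3,4,6-tribromo-2-(1,3-dioxolan-2-yl)phenoxy]benzaldehyde F5, and aqueous HCl in THF should release the second formyl group to give 4.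

Step 1. Bromine may attack at the formyl-bearing carbon with loss of the formyl group (ipso substitution), or the reaction may stall after the first bromination next to the existing bromine. The fallback does not set out from a numbered compound: it replaces 1 by purchased 2,4,5-tribromophenol F6 and comes back at 2. Magnesium-mediated ortho-formylation (MgCl2, Et3N, paraformaldehyde, MeCN, reflux) should place the formyl group on the only free ortho carbon, so the bromine pattern of ring B is bought and no bromination is needed.

**Further compounds**
F1 | step 3 | 1-{2,4-dibromo-6-[3,4,6-tribromo-2-(1-hydroxyethyl)phenoxy]phenyl}ethanol (mixture of diastereomers) | CC(O)c1c(Br)cc(Br)cc1Oc1c(Br)cc(Br)c(Br)c1C(C)O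
F2 | step 3 | 1-[2-(2-acetyl-3,4,6-tribromophenoxy)-4,6-dibromophenyl]ethanone | CC(=O)c1c(Br)cc(Br)cc1Oc1c(Br)cc(Br)c(Br)c1C(C)=O
F3 | step 3 | 3,5,6-tribromo-2-[2-(acetyloxy)-3,5-dibromophenoxy]phenyl acetate | CC(=O)Oc1c(Br)cc(Br)cc1Oc1c(Br)cc(Br)c(Br)c1OC(C)=O
F4 | step 2 | 3,4,6-tribromo-2-(1,3-dioxolan-2-yl)phenol | Oc1c(Br)cc(Br)c(Br)c1C1OCCO1
F5 | step 2 | 2,4-dibromo-6-[3,4,6-tribromo-2-(1,3-dioxolan-2-yl)phenoxy]benzaldehyde | O=Cc1c(Br)cc(Br)cc1Oc1c(Br)cc(Br)c(Br)c1C1OCCO1
F6 | step 1 | 2,4,5-tribromophenol | Oc1cc(Br)c(Br)cc1Br
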